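**Plan**

1. Retrosynthesis first cuts the linoleate C–O bond, then the bond between the first and second carbon of the oxobutyl chain on C-b (a Wittig alkene, later reduced), which leaves a cyclobutane ester.
2. The ring bond CMe2–C-b (C-b is the ring CH carrying the oxobutyl chain, its first chain carbon now an ester carbon) is undone as a 1,2-shift onto the CMe2–C(=O) bond of a 5-diazo-2,2-dimethylcyclopentanone. This works because the quaternary CMe2 carbon flanks C-b, and because C-a (the ring CH bearing the C(=CH2) unit) becomes the β-carbon of that cyclopentanone.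
3. The last cut is C-a–C(=CH2): conjugate addition of a 2-boryl-1-alkene (from 4-pentyn-1-ol) to 5,5-dimethylcyclopent-2-enone (from 2,2-dimethylcyclopentanone).
4. Forward: boronate and enone are joined at C-a, the only α-methylene is turned into the diazo carbon, the five-membered ring is contracted to the single ring of the target, the chain on C-b is grown, and the linoleate is attached last.
5. Stereochemistry: C-a comes from an (S)-BINAP–rhodium 1,4-addition, C-b from methoxide equilibration of the ester to trans, and both Z alkenes arrive with linoleic acid.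

Key step: step 7

Remark: compound 8 is drawn as its hydrogen-bonded Z hydroxymethylene tautomer; it equilibrates with the keto aldehyde form, and either form reacts in step 6.

**Route**

Step 1
Reactants: 1 4-pentyn-1-ol
Product: 2 tert-butyldimethyl(pent-4-yn-1-yloxy)silane
Conditions: TBSCl, imidazole, CH2Cl2, 0 °C → rt
Reagents that add atoms: tert-butyldimethylsilyl chloride, CC(C)(C)[Si](C)(C)Cl
Why: Standard silylation of a primary alcohol with a silyl chloride and imidazole, in which the terminal alkyne is inert and the resulting ether should withstand the hydride, base, photolysis and ylide conditions that follow until step 11.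

Step 2
Reactants: 2 tert-butyldimethyl(pent-4-yn-1-yloxy)silane
Product: 4 2-[5-(tert-butyldimethylsilyloxy)pent-1-en-2-yl]-4,4,5,5-tetramethyl-1,3,2-dioxaborolane, via alkenylalane 3 (not isolated)
Conditions: NiCl2(dppp) (cat., dppp = 1,3-bis(diphenylphosphino)propane), i-Bu2AlH, THF, 0 °C → rt; then MeOBpin, 0 → 80 °C
Reagents that add atoms: 2-methoxy-4,4,5,5-tetramethyl-1,3,2-dioxaborolane (MeOBpin), COB1OC(C)(C)C(C)(C)O1
Why: Nickel–bisphosphine-catalysed Markovnikov hydroalumination of terminal alkyl alkynes places aluminium on the internal carbon, and the 1,1-disubstituted alkenylalane is known to undergo aluminium-to-boron exchange with methoxy(pinacolato)borane to give the internal alkenyl boronate.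

Step 3
Reactants: 5 2,2-dimethylcyclopentanone
Product: 6 5,5-dimethylcyclopent-2-en-1-one
Conditions: IBX (2-iodoxybenzoic acid), DMSO/fluorobenzene, 65 °C
Reagents that add atoms: none
Why: IBX dehydrogenation of a ketone to the enone proceeds through the enol, which here can form on one side only because the other α-carbon is quaternary, and the product cannot be oxidised further to a dienone.

Step 4
Reactants: 6 5,5-dimethylcyclopent-2-en-1-one; 4 2-[5-(tert-butyldimethylsilyloxy)pent-1-en-2-yl]-4,4,5,5-tetramethyl-1,3,2-dioxaborolane
Product: 7 (4S)-4-[5-(tert-butyldimethylsilyloxy)pent-1-en-2-yl]-2,2-dimethylcyclopentan-1-one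
Conditions: [RhCl(C2H4)2]2 (cat.), (S)-BINAP, aq. KOH (substoichiometric), 1,4-dioxane, 50 °C
Reagents that add atoms: none
Why: Hayashi–Miyaura asymmetric 1,4-addition, in which the alkenylrhodium species carrying (S)-BINAP inserts the enone from its 2si face, the sense established for cyclopent-2-enone, so that C-a is set as S; the β-carbon is unhindered because the gem-dimethyl group lies on the far side of the carbonyl, and water releases the ketone from the rhodium enolate.

Step 5
Reactants: 7 (4S)-4-[5-(tert-butyldimethylsilyloxy)pent-1-en-2-yl]-2,2-dimethylcyclopentan-1-one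
Product: 8 (4R,5Z)-4-[5-(tert-butyldimethylsilyloxy)pent-1-en-2-yl]-5-(hydroxymethylidene)-2,2-dimethylcyclopentan-1-one
Conditions: NaH, HCO2Et, THF, 0 °C → rt; AcOH quench
Reagents that add atoms: ethyl formate, CCOC=O
Why: Crossed Claisen condensation with ethyl formate can occur only at the single α-methylene and is driven by the stabilised sodium enolate of the β-keto aldehyde, while C-a, being β to the carbonyl, is not enolisable and keeps its configuration (the descriptor changes only through substituent priorities).

Step 6
Reactants: 8 (4R,5Z)-4-[5-(tert-butyldimethylsilyloxy)pent-1-en-2-yl]-5-(hydroxymethylidene)-2,2-dimethylcyclopentan-1-one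
Product: 9 (4R)-4-[5-(tert-butyldimethylsilyloxy)pent-1-en-2-yl]-5-diazo-2,2-dimethylcyclopentan-1-one
Conditions: p-ABSA, Et3N, MeCN, 0 °C → rt, dark
Reagents that add atoms: 4-acetamidobenzenesulfonyl azide (p-ABSA), CC(=O)Nc1ccc(cc1)S(=O)(=O)N=[N+]=[N-]
Why: Regitz deformylative diazo transfer, in which the enolate adds to the sulfonyl azide and the triazoline fragments with loss of the N-formyl sulfonamide, leaving the diazo group on the former methylene carbon under conditions too mild to disturb C-a.

Step 7
Reactants: 9 (4R)-4-[5-(tert-butyldimethylsilyloxy)pent-1-en-2-yl]-5-diazo-2,2-dimethylcyclopentan-1-one; 10 methanol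
Product: 13 methyl (1R,4S)-4-[5-(tert-butyldimethylsilyloxy)pent-1-en-2-yl]-2,2-dimethylcyclobutane-1-carboxylate, via ketene 11 (not isolated), via cis ester 12 (not isolated)
Conditions: hν (λ > 300 nm, Pyrex), MeOH, 0 °C; then NaOMe (cat.), 50 °C
Reagents that add atoms: none
Why: Excitation of the ring-locked s-Z α-diazo ketone releases dinitrogen and, in concert or through the singlet α-keto carbene, the CMe2 carbon moves from the carbonyl carbon to the former diazo carbon, which forms the CMe2–C-b bond and gives cyclobutylidene ketene 11; this is the photochemical Wolff rearrangement as known for 2-diazocyclopentanones. No ring is closed by joining chain ends: the four-membered ring is what remains of the five-membered one once the carbonyl carbon has become exocyclic, so there is no cyclisation mode to satisfy. Methanol adds to the ketene, and C-protonation of the resulting ester enol from the face away from the alkenyl group is expected to give mainly cis ester 12. Methoxide then equilibrates C-b, the only epimerisable centre, to trans ester 13, where the ester avoids the alkenyl group on the configurationally fixed C-a. The step needs rearrangement to win over O–H insertion into methanol and over 1,2-hydride shift from C-a; the enforced s-Z geometry and the high migratory aptitude of the tertiary carbon favour the concerted shift, and the site of the diazo group and the identity of the migrating carbon are unambiguous because the other α-position is quaternary.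

Step 8
Reactants: 13 methyl (1R,4S)-4-[5-(tert-butyldimethylsilyloxy)pent-1-en-2-yl]-2,2-dimethylcyclobutane-1-carboxylate
Product: 14 (1R,4S)-4-[5-(tert-butyldimethylsilyloxy)pent-1-en-2-yl]-2,2-dimethylcyclobutane-1-carbaldehyde
Conditions: i-Bu2AlH (1.1 equiv), CH2Cl2, −78 °C; aq. potassium sodium tartrate
Reagents that add atoms: none
Why: Partial reduction of a hindered methyl ester with one equivalent of i-Bu2AlH at low temperature should stop at the aluminium hemiacetal, which releases the aldehyde only on work-up, while the silyl ether and alkene are inert and the trans arrangement at C-b is the thermodynamically preferred one.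

Step 9
Reactants: 14 (1R,4S)-4-[5-(tert-butyldimethylsilyloxy)pent-1-en-2-yl]-2,2-dimethylcyclobutane-1-carbaldehyde; 15 1-(triphenylphosphoranylidene)propan-2-one
Product: 16 (3E)-4-{(1R,4S)-4-[5-(tert-butyldimethylsilyloxy)pent-1-en-2-yl]-2,2-dimethylcyclobutyl}but-3-en-2-one
Conditions: toluene, 90 °C
Reagents that add atoms: none
Why: Wittig olefination with the stabilised acetonyl ylide should give the E enone under weakly basic conditions that leave C-b in its stable trans configuration, and the alkene geometry is of no consequence because the double bond is reduced next.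

Step 10
Reactants: 16 (3E)-4-{(1R,4S)-4-[5-(tert-butyldimethylsilyloxy)pent-1-en-2-yl]-2,2-dimethylcyclobutyl}but-3-en-2-one
Product: 17 4-{(1R,4S)-4-[5-(tert-butyldimethylsilyloxy)pent-1-en-2-yl]-2,2-dimethylcyclobutyl}butan-2-one
Conditions: [(Ph3P)CuH]6, H2O, degassed toluene, rt
Reagents that add atoms: none
Why: Conjugate reduction by the phosphine-stabilised copper hydride hexamer delivers hydride only to the β-carbon of the enone, water protonates the copper enolate, and the isolated 1,1-disubstituted alkene, the ketone carbonyl and the silyl ether are not touched.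

Step 11
Reactants: 17 4-{(1R,4S)-4-[5-(tert-butyldimethylsilyloxy)pent-1-en-2-yl]-2,2-dimethylcyclobutyl}butan-2-one
Product: 18 4-[(1R,4S)-4-(5-hydroxypent-1-en-2-yl)-2,2-dimethylcyclobutyl]butan-2-one
Conditions: HF·pyridine, pyridine, THF, 0 °C → rt
Reagents that add atoms: none
Why: Fluoride cleavage of the primary silyl ether under pyridine-buffered conditions should neither enolise the methyl ketone nor isomerise the 1,1-disubstituted alkene.

Step 12
Reactants: 18 4-[(1R,4S)-4-(5-hydroxypent-1-en-2-yl)-2,2-dimethylcyclobutyl]butan-2-one; 19 linoleic acid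
Product: 20 4-[(1S,2R)-3,3-dimethyl-2-(3-oxobutyl)cyclobutyl]pent-4-en-1-yl (9Z,12Z)-octadeca-9,12-dienoate (IN0146)
Conditions: DCC, DMAP (cat.), CH2Cl2, 0 °C → rt, under argon
Reagents that add atoms: none
Why: Steglich esterification, in which the O-acylisourea from linoleic acid and DCC is passed on by DMAP to the primary alcohol at room temperature, conditions under which the skipped Z,Z-diene should not isomerise.

**Compound list**

1 | 4-pentyn-1-ol | C#CCCCO | starting material
2 | tert-butyldimethyl(pent-4-yn-1-yloxy)silane | C#CCCCO[Si](C)(C)C(C)(C)C | intermediate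
3 | [5-(tert-butyldimethylsilyloxy)pent-1-en-2-yl]bis(2-methylpropyl)alumane | C=C(CCCO[Si](C)(C)C(C)(C)C)[Al](CC(C)C)CC(C)C | intermediate
4 | 2-[5-(tert-butyldimethylsilyloxy)pent-1-en-2-yl]-4,4,5,5-tetramethyl-1,3,2-dioxaborolane | C=C(CCCO[Si](C)(C)C(C)(C)C)B1OC(C)(C)C(C)(C)O1 | intermediate
5 | 2,2-dimethylcyclopentanone | CC1(C)CCCC1=O | starting material
6 | 5,5-dimethylcyclopent-2-en-1-one | CC1(C)CC=CC1=O | intermediate
7 | (4S)-4-[5-(tert-butyldimethylsilyloxy)pent-1-en-2-yl]-2,2-dimethylcyclopentan-1-one | C=C(CCCO[Si](C)(C)C(C)(C)C)[C@H]1CC(C)(C)C(=O)C1 | intermediate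
8 | (4R,5Z)-4-[5-(tert-butyldimethylsilyloxy)pent-1-en-2-yl]-5-(hydroxymethylidene)-2,2-dimethylcyclopentan-1-one | C=C(CCCO[Si](C)(C)C(C)(C)C)[C@H]1CC(C)(C)C(=O)/C1=C\O | intermediate
9 | (4R)-4-[5-(tert-butyldimethylsilyloxy)pent-1-en-2-yl]-5-diazo-2,2-dimethylcyclopentan-1-one | C=C(CCCO[Si](C)(C)C(C)(C)C)[C@H]1CC(C)(C)C(=O)C1=[N+]=[N-] | intermediate
10 | methanol | CO | starting material
11 | {(4R)-4-[5-(tert-butyldimethylsilyloxy)pent-1-en-2-yl]-2,2-dimethylcyclobutylidene}methanone (ketene) | C=C(CCCO[Si](C)(C)C(C)(C)C)[C@H]1CC(C)(C)C1=C=O | intermediate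
12 | methyl (1S,4S)-4-[5-(tert-butyldimethylsilyloxy)pent-1-en-2-yl]-2,2-dimethylcyclobutane-1-carboxylate (cis) | C=C(CCCO[Si](C)(C)C(C)(C)C)[C@H]1CC(C)(C)[C@H]1C(=O)OC | intermediate
13 | methyl (1R,4S)-4-[5-(tert-butyldimethylsilyloxy)pent-1-en-2-yl]-2,2-dimethylcyclobutane-1-carboxylate (trans) | C=C(CCCO[Si](C)(C)C(C)(C)C)[C@H]1CC(C)(C)[C@@H]1C(=O)OC | intermediate
14 | (1R,4S)-4-[5-(tert-butyldimethylsilyloxy)pent-1-en-2-yl]-2,2-dimethylcyclobutane-1-carbaldehyde | C=C(CCCO[Si](C)(C)C(C)(C)C)[C@H]1CC(C)(C)[C@@H]1C=O | intermediate
15 | 1-(triphenylphosphoranylidene)propan-2-one | CC(=O)C=P(c1ccccc1)(c1ccccc1)c1ccccc1 | starting material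
16 | (3E)-4-{(1R,4S)-4-[5-(tert-butyldimethylsilyloxy)pent-1-en-2-yl]-2,2-dimethylcyclobutyl}but-3-en-2-one | C=C(CCCO[Si](C)(C)C(C)(C)C)[C@H]1CC(C)(C)[C@@H]1/C=C/C(C)=O | intermediate
17 | 4-{(1R,4S)-4-[5-(tert-butyldimethylsilyloxy)pent-1-en-2-yl]-2,2-dimethylcyclobutyl}butan-2-one | C=C(CCCO[Si](C)(C)C(C)(C)C)[C@H]1CC(C)(C)[C@@H]1CCC(C)=O | intermediate
18 | 4-[(1R,4S)-4-(5-hydroxypent-1-en-2-yl)-2,2-dimethylcyclobutyl]butan-2-one | C=C(CCCO)[C@H]1CC(C)(C)[C@@H]1CCC(C)=O | intermediate
19 | linoleic acid, (9Z,12Z)-octadeca-9,12-dienoic acid | CCCCC/C=C\C/C=C\CCCCCCCC(=O)O | starting material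
20 | 4-[(1S,2R)-3,3-dimethyl-2-(3-oxobutyl)cyclobutyl]pent-4-en-1-yl (9Z,12Z)-octadeca-9,12-dienoate (IN0146) | C=C(CCCOC(=O)CCCCCCC/C=C\C/C=C\CCCCC)[C@H]1CC(C)(C)[C@@H]1CCC(C)=O | target

**Step count**

Total: 12 steps. Longest linear sequence: 11 steps (steps 1, 2 and 4 to 12, from 4-pentyn-1-ol).

**Steps most likely to fail**

Step 7. The carbene may be diverted into O–H insertion with methanol or into a 1,2-hydride shift from C-a that gives the conjugated cyclopentenone, and strain in the forming four-membered ring may slow the desired shift. The fallback makes the same CMe2-to-C-b shift by a semibenzilic (quasi-Favorskii) contraction, known for α-halo ketones that cannot form a cyclopropanone, including cyclopentanone-to-cyclobutane contractions in caged systems. It sets out from ketone 7. Enolisation with LiN(SiMe3)2 in THF at −78 °C and chlorination with N-chlorosuccinimide should give (4R,5R)-5-chloro-4-[5-(tert-butyldimethylsilyloxy)pent-1-en-2-yl]-2,2-dimethylcyclopentan-1-one F1. NaOMe in MeOH then adds to the carbonyl, the CMe2 carbon migrates with loss of chloride, and the same methoxide equilibrates the ester to trans, so the route is rejoined at 13.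

Step 4. Transmetalation of the hindered 1,1-disubstituted alkenyl boronate may be slow, protodeboronation may outrun addition, or facial discrimination may be insufficient. The fallback changes both the nucleophile and the catalytic metal. Alkenylalane 3 is generated from 2 as in step 2 but not borylated, and is added to enone 6 under copper catalysis (Cu(OTf)2, chiral phosphoramidite ligand, Et2O, −30 °C). This asymmetric conjugate addition is known for alkenylalanes made by hydroalumination. Aqueous work-up of the aluminium enolate returns 7 directly, and no compound outside the list is formed (F0).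

Step 8. Over-reduction to the primary alcohol or incomplete conversion of the hindered ester is possible. The fallback goes through the alcohol oxidation level. From 13, LiAlH4 in THF at 0 °C should give {(1R,4S)-4-[5-(tert-butyldimethylsilyloxy)pent-1-en-2-yl]-2,2-dimethylcyclobutyl}methanol F2. Dess–Martin periodinane with NaHCO3 in CH2Cl2 then oxidises it to the aldehyde, and the route is rejoined at 14.

**Further compounds**

F1 | step 7 | (4R,5R)-5-chloro-4-[5-(tert-butyldimethylsilyloxy)pent-1-en-2-yl]-2,2-dimethylcyclopentan-1-one | C=C(CCCO[Si](C)(C)C(C)(C)C)[C@H]1CC(C)(C)C(=O)[C@@H]1Cl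
F0 | step 4 | none | none
F2 | step 8 | {(1R,4S)-4-[5-(tert-butyldimethylsilyloxy)pent-1-en-2-yl]-2,2-dimethylcyclobutyl}methanol | C=C(CCCO[Si](C)(C)C(C)(C)C)[C@H]1CC(C)(C)[C@@H]1CO
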